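The earlier runs and the new flask stem from a simulated flask from invented constants; the scatter is artificial.

The constants of this flask are not given, so one has to be read from the curves, whose rate at first grows as target accumulates.

| setting | Sunday's | Thursday's | Friday's | Wednesday's |
|---|---|---|---|---|
| substrate | 0.500 M | 0.500 M | 0.500 M | 1.50 M |
| coupling partner | 1.00 M | 1.00 M | 3.00 M | 0.500 M |
| free catalyst | 0.0250 M | 0.0380 M | 0.0250 M | 0.0250 M |
| time |  |  |  | 7.8 h |

| run | time / h | [target] / M |
|---|---|---|
| Sunday's run | 0.28 | 0.0053 |
| Sunday's run | 0.85 | 0.0039 |
| Sunday's run | 1.6 | 0.0159 |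
| Sunday's run | 2.6 | 0.0619 |
| Sunday's run | 3.7 | 0.1306 |
| Sunday's run | 4.9 | 0.2150 |
| Sunday's run | 6.3 | 0.3193 |
| Sunday's run | 7.8 | 0.3943 |
| Thursday's run | 0.28 | 0.0029 |
| Thursday's run | 0.85 | 0.0051 |
| Thursday's run | 1.6 | 0.0319 |
| Thursday's run | 2.6 | 0.0852 |
| Thursday's run | 3.7 | 0.1696 |
| Thursday's run | 4.9 | 0.2677 |
| Thursday's run | 6.3 | 0.3633 |
| Thursday's run | 7.8 | 0.4268 |
| Friday's run | 0.28 | 0.0033 |
| Friday's run | 0.85 | 0.0176 |
| Friday's run | 1.6 | 0.0978 |
| Friday's run | 2.6 | 0.3251 |
| Friday's run | 3.7 | 0.4647 |
| Friday's run | 4.9 | 0.4948 |
| Friday's run | 6.3 | 0.4984 |
| Friday's run | 7.8 | 0.4978 |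

(readings scatter by 0.002 M)

- Overall: substrate + coupling partner -> target, with free catalyst as catalyst.
- Constant volume, constant temperature.
- Bound and free are read together.
- An order is taken over about fifteen percent of the charge, up and down.

- order of the initial rate in [coupling partner], near the charge of the Sunday's run, the rate being that where two percent of its substrate are target
- order of the initial rate in [free catalyst], near the charge of the Sunday's run, the rate being that where two percent of its substrate are target
- target in the Wednesday's run at 7.8 h, as a share of the substrate charged

The reckoning below is my own. Its working quantity is the target-assisted constant, defined as the rate divided by the product of substrate, coupling partner and target (an apparent third-order constant). Friday's steep stretch gives a first value. Between 1.6 h and 2.6 h, target rises at 0.227 M h⁻¹, about 9.06 times the rate over Friday's first two readings. Any catalyst contribution is counted in the constant.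

Friday, mid-stretch target 0.211 M:

constant = rate / (target × substrate × partner) = 1.34 L² mol⁻² h⁻¹

Sunday's readings bracket the two-percent point, 0.0100 M of target, and their slope there is 0.0160 M h⁻¹. The constant claims 40.5% of that rate. This share is first order in partner and, at fixed target, zero order in catalyst. If the remainder has an order between zero and one in each, the order in partner is at least that share read as a fraction, and the order in catalyst at most 59.5% read the same way.

In Wednesday's flask the coupling partner, charged at 0.500 M against 1.50 M of substrate, is the limiting reagent, so target can reach 33.3% of the substrate. The natural logarithm of target over remaining partner then climbs in a straight line. Its slope is the constant × substrate × partner charge, with substrate taken at 1.25 M, where half the partner has gone. Sunday's reading at 1.6 h serves as the seed: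

start −3.42, slope 0.835 h⁻¹, giving 28.4%

The weak link is the constant, because Friday's stretch has 2.79 M of partner against Wednesday's charge of 0.500 M. Sunday's stretch from 3.7 h to 4.9 h has 0.827 M and reads 1.50 L² mol⁻² h⁻¹. Reforged with it, the line gives 30.6%, the figure I commit to.

The forecast gives 0.75 in partner, 0.45 in catalyst and 32% for Wednesday, resting on “a catalyst-driven background of about 40%”. My reckoning differs there, since it leaves a remainder of 59.5%.

Wednesday's flask gives 31.1%, and the fit with the true steps forecasts 31.2%; the orders are 0.64 in partner, below the forecast's, and 0.45 in catalyst.

    active catalyst + substrate → catalyst-substrate complex (3.960 L mol⁻¹ h⁻¹)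
    catalyst-substrate complex + coupling partner → loaded catalyst (3.852 L mol⁻¹ h⁻¹)
    loaded catalyst → target + active catalyst (4.032 h⁻¹)
    free catalyst + coupling partner → active catalyst + coupling partner (0.9504 L mol⁻¹ h⁻¹)
    substrate + coupling partner + target → 2 target (1.314 L² mol⁻² h⁻¹)

Against Sunday's rate of 0.020 M h⁻¹ at two percent, Friday's constant claims 31.9%, so the remainder's order in partner is 0.471. Against Friday's rate of 0.040 M h⁻¹ at the same target, it claims 49.3%.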